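**Retrosynthetic overview**
1. Target 27 is cut at the coumarate ester C–O bond into oxepine alcohol 22 and phenol-silylated p-coumaric acid 25; all silicon-based groups leave in one final fluoride step.
2. 22 is opened at O1–C2 of the 2,3,4,7-tetrahydrooxepine (O1, quaternary C2, C3, C4, C5=C6, C7). O1–C2 lies β to the aryl ketone (through Cα) and α to the carboxyl, so the ring is the conjugate adduct of the C7 allylic hydroxyl to a 2-alkyl-3-aroylacrylate (seco diol 21).
3. The C2=Cα bond of 21 comes from ester 12 and arylglyoxal 16 by aldol addition and elimination.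
4. The Z C5=C6 alkene of 12 comes from α-silyloxy ketone 8 and the 4-carboxybutyl ylide; 8 comes from bromide 3 and Weinreb amide 6; the E side-chain alkene comes from allylic oxidation of 5-bromo-2-methylpent-2-ene.
5. Ring order: both benzene rings are bought; the oxepine, with the only stereocentre, is closed in step 13.

Key step: step 13

Assumption: the facial preference of the squaramide catalyst on this substrate cannot be predicted with certainty; the catalyst is used as the pseudoenantiomer that delivers the drawn configuration at C2.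

**Step 1**
Reactants: 1 5-bromo-2-methylpent-2-ene
Product: 2 (E)-5-bromo-2-methylpent-2-en-1-ol
Conditions: SeO2 (0.3 equiv), t-BuOOH (3 equiv), salicylic acid (0.1 equiv), CH2Cl2, 0 °C → rt
Reagents that add atoms: selenium dioxide, O=[Se]=O; tert-butyl hydroperoxide, CC(C)(C)OO
Why: SeO2-catalysed allylic oxidation (ene reaction, then [2,3]-sigmatropic shift) of a gem-dimethyl trisubstituted alkene should hydroxylate the methyl trans to the chain and so fix the E side-chain alkene; the primary bromide is inert.

**Step 2**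
Reactants: 2 (E)-5-bromo-2-methylpent-2-en-1-ol
Product: 3 (E)-[(5-bromo-2-methylpent-2-en-1-yl)oxy]triethylsilane
Conditions: Et3SiCl, imidazole, CH2Cl2, 0 °C
Reagents that add atoms: chlorotriethylsilane, CC[Si](Cl)(CC)CC
Why: Imidazole-promoted silyl ether formation gives a triethylsilyl ether that tolerates organomagnesium, amide and ylide bases and is later removed with dilute acid.

**Step 3**
Reactants: 4 methyl glycolate
Product: 5 methyl 2-(triethylsilyloxy)acetate
Conditions: Et3SiCl, imidazole, CH2Cl2, 0 °C
Reagents that add atoms: chlorotriethylsilane, CC[Si](Cl)(CC)CC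
Why: Silyl ether formation on the glycolate hydroxyl provides the oxygenated two-carbon unit (C6–C7) in protected form.

**Step 4**
Reactants: 5 methyl 2-(triethylsilyloxy)acetate
Product: 6 N-methoxy-N-methyl-2-(triethylsilyloxy)acetamide
Conditions: MeNH(OMe)·HCl (1.5 equiv), i-PrMgCl (3 equiv), THF, −20 → 0 °C
Reagents that add atoms: N,O-dimethylhydroxylamine hydrochloride, CNOC.Cl
Why: Weinreb amide formation from an ester with the chloromagnesium amide of N,O-dimethylhydroxylamine proceeds at low temperature and leaves the silyl ether untouched.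

**Step 5**
Reactants: 3 (E)-[(5-bromo-2-methylpent-2-en-1-yl)oxy]triethylsilane; 6 N-methoxy-N-methyl-2-(triethylsilyloxy)acetamide
Product: 8 (E)-6-methyl-1,7-bis(triethylsilyloxy)hept-5-en-2-one, via Grignard reagent 7 (not isolated)
Conditions: Mg turnings (I2-activated), THF, rt → 40 °C; then 6, THF, −20 → 0 °C; aq NH4Cl
Reagents that add atoms: none
Why: Weinreb ketone synthesis: the homoallylic Grignard reagent adds once because the magnesium-chelated tetrahedral adduct survives until work-up, and the remote E alkene is not affected.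

**Step 6**
Reactants: 8 (E)-6-methyl-1,7-bis(triethylsilyloxy)hept-5-en-2-one; 9 (4-carboxybutyl)triphenylphosphonium bromide
Product: 11 (5Z,9E)-10-methyl-11-(triethylsilyloxy)-6-[(triethylsilyloxy)methyl]undeca-5,9-dienoic acid, via phosphorus ylide 10 (not isolated)
Conditions: 9 (2 equiv), NaN(SiMe3)2 (4 equiv), THF, 0 °C → rt; then 8, −78 °C → rt; aq NH4Cl
Reagents that add atoms: none
Why: Wittig olefination of an α-alkoxy ketone with a non-stabilised ylide is known to place the oxygenated CH2 cis to the ylide-derived chain, so C5=C6 should form with C7 and C4 on the same side (5Z); the carboxylate lets the acid be separated from Ph3PO by extraction.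

**Step 7**
Reactants: 11 (5Z,9E)-10-methyl-11-(triethylsilyloxy)-6-[(triethylsilyloxy)methyl]undeca-5,9-dienoic acid
Product: 12 2-(trimethylsilyl)ethyl (5Z,9E)-10-methyl-11-(triethylsilyloxy)-6-[(triethylsilyloxy)methyl]undeca-5,9-dienoate
Conditions: Me3SiCH2CH2OH, N,N'-dicyclohexylcarbodiimide (DCC), 4-(dimethylamino)pyridine (DMAP, cat.), CH2Cl2, 0 °C → rt
Reagents that add atoms: 2-(trimethylsilyl)ethanol, C[Si](C)(C)CCO
Why: Steglich esterification gives the 2-(trimethylsilyl)ethyl ester, which is stable to amide bases and dilute acid and is cleaved by fluoride at the end.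

**Step 8**
Reactants: 13 2',5'-dihydroxyacetophenone
Product: 14 2',5'-bis(triisopropylsilyloxy)acetophenone
Conditions: i-Pr3SiCl (2.5 equiv), imidazole, DMAP (cat.), DMF, 50 °C
Reagents that add atoms: chlorotriisopropylsilane, CC(C)[Si](Cl)(C(C)C)C(C)C
Why: Silylation of both phenols (the hydrogen-bonded ortho one needs warming) gives bulky silyl ethers that later block chromanone formation and resist the bases used downstream.

**Step 9**
Reactants: 14 2',5'-bis(triisopropylsilyloxy)acetophenone
Product: 16 2-[2,5-bis(triisopropylsilyloxy)phenyl]-2-oxoacetaldehyde, via glyoxal hydrate 15 (not isolated)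
Conditions: SeO2 (1.5 equiv), 1,4-dioxane/H2O (20:1), 100 °C; filtration; then toluene azeotrope, 4 Å molecular sieves
Reagents that add atoms: selenium dioxide, O=[Se]=O
Why: Riley oxidation converts the methyl group of an aryl methyl ketone into the aldehyde; the hydrate first obtained is dried to the free arylglyoxal before use.

**Step 10**
Reactants: 12 2-(trimethylsilyl)ethyl (5Z,9E)-10-methyl-11-(triethylsilyloxy)-6-[(triethylsilyloxy)methyl]undeca-5,9-dienoate; 16 2-[2,5-bis(triisopropylsilyloxy)phenyl]-2-oxoacetaldehyde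
Product: 18 2-(trimethylsilyl)ethyl (5Z,9E)-2-{2-[2,5-bis(triisopropylsilyloxy)phenyl]-1-hydroxy-2-oxoethyl}-10-methyl-11-(triethylsilyloxy)-6-[(triethylsilyloxy)methyl]undeca-5,9-dienoate (mixture of diastereomers), via lithium enolate 17 (not isolated)
Conditions: LiN(i-Pr)2 (1.1 equiv), THF, −78 °C; then 16, −78 °C; AcOH quench at −78 °C
Reagents that add atoms: none
Why: Aldol addition of the lithium ester enolate to the aldehyde carbon of the arylglyoxal, which is more electrophilic and less hindered than the ortho-substituted aryl ketone, forms the C2–Cα bond; the two new stereocentres are erased in step 11.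

**Step 11**
Reactants: 18 aldol adduct
Product: 20 2-(trimethylsilyl)ethyl (2E,5Z,9E)-2-{2-[2,5-bis(triisopropylsilyloxy)phenyl]-2-oxoethylidene}-10-methyl-11-(triethylsilyloxy)-6-[(triethylsilyloxy)methyl]undeca-5,9-dienoate, via mesylate 19 (not isolated)
Conditions: MsCl, Et3N, CH2Cl2, −20 °C; then DBU, 0 °C → rt
Reagents that add atoms: none
Why: Mesylation of the carbinol and E1cB elimination through the ester enolate should give the 2-alkyl-3-aroylacrylate, with the E isomer (aroyl trans to the ester) expected as the more stable product; any Z isomer is removed by chromatography.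

**Step 12**
Reactants: 20 bis(triethylsilyl) seco aroylacrylate
Product: 21 2-(trimethylsilyl)ethyl (2E,5Z,9E)-2-{2-[2,5-bis(triisopropylsilyloxy)phenyl]-2-oxoethylidene}-11-hydroxy-6-(hydroxymethyl)-10-methylundeca-5,9-dienoate
Conditions: AcOH/THF/H2O (3:1:1), 0 °C → rt; used at once
Reagents that add atoms: none
Why: Acid-catalysed hydrolysis of primary triethylsilyl ethers is much faster than that of aryl triisopropylsilyl ethers or the ester, and dilute acetic acid should neither add to nor cyclise the acceptor, so the diol is freed without background ring closure.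

**Step 13**
Reactants: 21 seco diol aroylacrylate
Product: 22 2-(trimethylsilyl)ethyl (R)-2-{2-[2,5-bis(triisopropylsilyloxy)phenyl]-2-oxoethyl}-6-[(E)-5-hydroxy-4-methylpent-3-en-1-yl]-2,3,4,7-tetrahydrooxepine-2-carboxylate
Conditions: N-[3,5-bis(trifluoromethyl)phenyl]squaramide of 9-amino-9-deoxy-epi-quinidine or 9-amino-9-deoxy-epi-quinine (10 mol%, whichever leads to the R product), toluene (0.02 M), 4 Å molecular sieves, −20 °C; cold filtration through silica to remove the catalyst
Reagents that add atoms: none
Why: Proposed new method: the quinuclidine nitrogen of the catalyst should activate the C7 hydroxyl as a general base while the squaramide N–H pair binds the aryl ketone oxygen, the oxygen then adds to C2 (β to the ketone, α to the ester) and the resulting enol is protonated at Cα, which is the mechanism of the known bifunctional amine/hydrogen-bond-donor catalysed cycloetherification of hydroxy enones to tetrahydrofurans and tetrahydropyrans, here extended to a seven-membered ring and a fully substituted acceptor carbon. The oxepine closes in the 7-exo-trig mode (O1–C2 formed, C2=Cα exocyclic); attack at Cα would be an 8-endo closure and is not expected to compete. The C2 stereocentre is set by the catalyst alone: delivery of oxygen to the Re face of C2 (CO2R > Cα > C3) gives the R configuration. The step needs ring-size, site and facial selectivity: the Z C5=C6 alkene holds the C7 hydroxyl and the C4 tether cis, the side-chain hydroxyl could only close a macrocycle, the silylated ortho-phenol cannot form a chromanone, and the single E geometry of the acceptor presents one defined face pattern to the catalyst. Because the addition is reversible and base could also move the double bond out of conjugation through the C3 protons, the reaction is run cold and dilute and is stopped before equilibration erodes the enantiomeric purity.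

**Step 14**
Reactants: 23 p-coumaric acid
Product: 25 (E)-4-(tert-butyldimethylsilyloxy)cinnamic acid, via silyl ester 24 (not isolated)
Conditions: t-BuMe2SiCl (2.5 equiv), imidazole, DMF, rt; then AcOH/THF/H2O, rt
Reagents that add atoms: tert-butyldimethylsilyl chloride, CC(C)(C)[Si](C)(C)Cl
Why: Silylation of phenol and acid followed by selective hydrolysis of the labile silyl ester under mild acid, which aryl silyl ethers withstand, gives the phenol-protected acid.

**Step 15**
Reactants: 22 oxepine alcohol; 25 (E)-4-(tert-butyldimethylsilyloxy)cinnamic acid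
Product: 26 2-(trimethylsilyl)ethyl (R)-2-{2-[2,5-bis(triisopropylsilyloxy)phenyl]-2-oxoethyl}-6-[(E)-5-{[(E)-3-(4-tert-butyldimethylsilyloxyphenyl)prop-2-enoyl]oxy}-4-methylpent-3-en-1-yl]-2,3,4,7-tetrahydrooxepine-2-carboxylate
Conditions: DCC, DMAP (cat.), CH2Cl2, 0 °C
Reagents that add atoms: none
Why: Steglich esterification of the only free hydroxyl, the primary allylic one of the side chain; the tertiary ether, ketone and esters are inert to the carbodiimide and the cold, weakly basic medium should not open the ring.

**Step 16**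
Reactants: 26 fully protected target
Product: 27 (R)-2-[2-(2,5-dihydroxyphenyl)-2-oxoethyl]-6-[(E)-5-{[(E)-3-(4-hydroxyphenyl)prop-2-enoyl]oxy}-4-methylpent-3-en-1-yl]-2,3,4,7-tetrahydrooxepine-2-carboxylic acid
Conditions: Bu4NF (8 equiv), AcOH (8 equiv), THF, 0 °C → rt; pH 4 buffer work-up
Reagents that add atoms: none
Why: Fluoride cleaves the three aryl silyl ethers and fragments the 2-(trimethylsilyl)ethyl ester to ethylene and Me3SiF, while acetic acid keeps the medium near neutral so that the β-alkoxy ketone should not open by elimination and C2 is kept.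

**Compound list**
1 | 5-bromo-2-methylpent-2-ene | CC(C)=CCCBr | starting material
2 | (E)-5-bromo-2-methylpent-2-en-1-ol | C/C(=C\CCBr)CO | intermediate
3 | (E)-[(5-bromo-2-methylpent-2-en-1-yl)oxy]triethylsilane | C/C(=C\CCBr)CO[Si](CC)(CC)CC | intermediate
4 | methyl glycolate | COC(=O)CO | starting material
5 | methyl 2-(triethylsilyloxy)acetate | COC(=O)CO[Si](CC)(CC)CC | intermediate
6 | N-methoxy-N-methyl-2-(triethylsilyloxy)acetamide | CON(C)C(=O)CO[Si](CC)(CC)CC | intermediate
7 | (E)-[4-methyl-5-(triethylsilyloxy)pent-3-en-1-yl]magnesium bromide | C/C(=C\CC[Mg]Br)CO[Si](CC)(CC)CC | intermediate (not isolated)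
8 | (E)-6-methyl-1,7-bis(triethylsilyloxy)hept-5-en-2-one | C/C(=C\CCC(=O)CO[Si](CC)(CC)CC)CO[Si](CC)(CC)CC | intermediate
9 | (4-carboxybutyl)triphenylphosphonium bromide | [Br-].OC(=O)CCCC[P+](c1ccccc1)(c1ccccc1)c1ccccc1 | starting material
10 | sodium 5-(triphenylphosphoranylidene)pentanoate | [Na+].[O-]C(=O)CCCC=P(c1ccccc1)(c1ccccc1)c1ccccc1 | intermediate (not isolated)
11 | (5Z,9E)-10-methyl-11-(triethylsilyloxy)-6-[(triethylsilyloxy)methyl]undeca-5,9-dienoic acid | C/C(=C\CC/C(CO[Si](CC)(CC)CC)=C/CCCC(=O)O)CO[Si](CC)(CC)CC | intermediate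
12 | 2-(trimethylsilyl)ethyl ester of 11 | C/C(=C\CC/C(CO[Si](CC)(CC)CC)=C/CCCC(=O)OCC[Si](C)(C)C)CO[Si](CC)(CC)CC | intermediate
13 | 2',5'-dihydroxyacetophenone | CC(=O)c1cc(O)ccc1O | starting material
14 | 2',5'-bis(triisopropylsilyloxy)acetophenone | CC(=O)c1cc(O[Si](C(C)C)(C(C)C)C(C)C)ccc1O[Si](C(C)C)(C(C)C)C(C)C | intermediate
15 | 1-[2,5-bis(triisopropylsilyloxy)phenyl]-2,2-dihydroxyethanone (glyoxal hydrate) | OC(O)C(=O)c1cc(O[Si](C(C)C)(C(C)C)C(C)C)ccc1O[Si](C(C)C)(C(C)C)C(C)C | intermediate (not isolated)
16 | 2-[2,5-bis(triisopropylsilyloxy)phenyl]-2-oxoacetaldehyde | O=CC(=O)c1cc(O[Si](C(C)C)(C(C)C)C(C)C)ccc1O[Si](C(C)C)(C(C)C)C(C)C | intermediate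
17 | lithium enolate of 12 | C/C(=C\CC/C(CO[Si](CC)(CC)CC)=C/CCC=C(O[Li])OCC[Si](C)(C)C)CO[Si](CC)(CC)CC | intermediate (not isolated)
18 | aldol adduct (Cα carbinol, diastereomer mixture) | C/C(=C\CC/C(CO[Si](CC)(CC)CC)=C/CCC(C(=O)OCC[Si](C)(C)C)C(O)C(=O)c1cc(O[Si](C(C)C)(C(C)C)C(C)C)ccc1O[Si](C(C)C)(C(C)C)C(C)C)CO[Si](CC)(CC)CC | intermediate
19 | methanesulfonate of 18 | C/C(=C\CC/C(CO[Si](CC)(CC)CC)=C/CCC(C(=O)OCC[Si](C)(C)C)C(OS(C)(=O)=O)C(=O)c1cc(O[Si](C(C)C)(C(C)C)C(C)C)ccc1O[Si](C(C)C)(C(C)C)C(C)C)CO[Si](CC)(CC)CC | intermediate (not isolated)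
20 | bis(triethylsilyl) seco aroylacrylate (2E,5Z,9E) | C/C(=C\CC/C(CO[Si](CC)(CC)CC)=C/CC/C(C(=O)OCC[Si](C)(C)C)=C\C(=O)c1cc(O[Si](C(C)C)(C(C)C)C(C)C)ccc1O[Si](C(C)C)(C(C)C)C(C)C)CO[Si](CC)(CC)CC | intermediate
21 | seco diol aroylacrylate (2E,5Z,9E), key-step precursor | C/C(=C\CC/C(CO)=C/CC/C(C(=O)OCC[Si](C)(C)C)=C\C(=O)c1cc(O[Si](C(C)C)(C(C)C)C(C)C)ccc1O[Si](C(C)C)(C(C)C)C(C)C)CO | intermediate
22 | (R)-oxepine alcohol, key-step product | C/C(=C\CCC1=CCC[C@@](CC(=O)c2cc(O[Si](C(C)C)(C(C)C)C(C)C)ccc2O[Si](C(C)C)(C(C)C)C(C)C)(C(=O)OCC[Si](C)(C)C)OC1)CO | intermediate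
23 | p-coumaric acid | O=C(O)/C=C/c1ccc(O)cc1 | starting material
24 | tert-butyldimethylsilyl (E)-4-(tert-butyldimethylsilyloxy)cinnamate | CC(C)(C)[Si](C)(C)OC(=O)/C=C/c1ccc(O[Si](C)(C)C(C)(C)C)cc1 | intermediate (not isolated)
25 | (E)-4-(tert-butyldimethylsilyloxy)cinnamic acid | O=C(O)/C=C/c1ccc(O[Si](C)(C)C(C)(C)C)cc1 | intermediate
26 | fully protected target | C/C(=C\CCC1=CCC[C@@](CC(=O)c2cc(O[Si](C(C)C)(C(C)C)C(C)C)ccc2O[Si](C(C)C)(C(C)C)C(C)C)(C(=O)OCC[Si](C)(C)C)OC1)COC(=O)/C=C/c1ccc(O[Si](C)(C)C(C)(C)C)cc1 | intermediate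
27 | CNP0602535.1 | C/C(=C\CCC1=CCC[C@@](CC(=O)c2cc(O)ccc2O)(C(=O)O)OC1)COC(=O)/C=C/c1ccc(O)cc1 | target

**Step count**
Total: 16 steps. Longest linear sequence: 11 steps (1, 2, 5, 6, 7, 10, 11, 12, 13, 15, 16).

**Steps most likely to fail**

Step 13 (proposed new method). The catalyst may discriminate poorly between the faces of C2 in a seven-membered closure onto a fully substituted carbon. Retro-addition and re-closure may erode the enantiomeric purity, and the base may shift the C2=Cα bond out of conjugation. The fallback sets out from 21 and returns at 22. The ring is closed without induction by the long-established base-mediated intramolecular oxa-Michael addition (t-BuOK, 10 mol%, THF, −40 °C) to give the racemic oxepine alcohol F1. F1 is resolved by preparative HPLC on a cellulose tris(3,5-dimethylphenylcarbamate) phase; the R enantiomer is 22. The unwanted (S)-oxepine alcohol F2 is returned to the racemate with the same base through the reversible ring opening and resolved again.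

Step 16. The 2-(trimethylsilyl)ethyl ester fragments slowly under buffered fluoride, and during the long exposure the coumarate ester may be cleaved or transferred. The fallback sets out from 22 and returns at 27. 22 is desilylated first (Bu4NF/AcOH, THF, rt, as long as needed) to the unprotected hydroxy acid F5. p-Coumaric acid 23 is converted to vinyl (E)-4-hydroxycinnamate F6 by transvinylation with vinyl acetate and catalytic Pd(OAc)2 (palladium diacetate, divalent palladium). The primary allylic hydroxyl of F5 is then acylated with F6 by immobilised Candida antarctica lipase B in t-BuOMe at 40 °C. This lipase acylates primary alcohols and leaves phenols and the hindered acid alone, so no protecting groups are needed.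

Step 11. The elimination may give a mixture of alkene geometries, or DBU may move the double bond into the C2=C3 position. The fallback sets out from 12 and returns at 20, replacing steps 10 and 11. Enolate 17 (LiN(i-Pr)2, THF, −78 °C) is trapped with ClP(OEt)2 to give the phosphonite F3, which is oxidised in the same flask with aqueous H2O2 to the α-phosphono ester F4. A Horner–Wadsworth–Emmons olefination of F4 with arylglyoxal 16 (LiCl, i-Pr2NEt, MeCN, 0 °C) forms the C2=Cα bond directly under mild base, with the E isomer expected.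

**Further compounds**
F1 | step 13 | racemic oxepine alcohol | C/C(=C\CCC1=CCCC(CC(=O)c2cc(O[Si](C(C)C)(C(C)C)C(C)C)ccc2O[Si](C(C)C)(C(C)C)C(C)C)(C(=O)OCC[Si](C)(C)C)OC1)CO
F2 | step 13 | (S)-oxepine alcohol | C/C(=C\CCC1=CCC[C@](CC(=O)c2cc(O[Si](C(C)C)(C(C)C)C(C)C)ccc2O[Si](C(C)C)(C(C)C)C(C)C)(C(=O)OCC[Si](C)(C)C)OC1)CO
F3 | step 11 | phosphonite, 2-(diethoxyphosphanyl) derivative of 12 | C/C(=C\CC/C(CO[Si](CC)(CC)CC)=C/CCC(C(=O)OCC[Si](C)(C)C)P(OCC)OCC)CO[Si](CC)(CC)CC
F4 | step 11 | α-phosphono ester, 2-(diethoxyphosphoryl) derivative of 12 | C/C(=C\CC/C(CO[Si](CC)(CC)CC)=C/CCC(C(=O)OCC[Si](C)(C)C)P(=O)(OCC)OCC)CO[Si](CC)(CC)CC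
F5 | step 16 | unprotected hydroxy acid, (R)-2-[2-(2,5-dihydroxyphenyl)-2-oxoethyl]-6-[(E)-5-hydroxy-4-methylpent-3-en-1-yl]-2,3,4,7-tetrahydrooxepine-2-carboxylic acid | C/C(=C\CCC1=CCC[C@@](CC(=O)c2cc(O)ccc2O)(C(=O)O)OC1)CO
F6 | step 16 | vinyl (E)-4-hydroxycinnamate | C=COC(=O)/C=C/c1ccc(O)cc1
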